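**Retrosynthetic overview**
1. Target 14 ⇒ aryl bromide 11 + prop-2-yn-1-ol 12: the (E)-3-hydroxypropenyl arm is attached last by hydroboration/Suzuki–Miyaura coupling.
2. 11 ⇒ aldehyde 6 + racemic aryloxy acid 9: the C7–C8 bond (benzylic carbinol carbon to the methyl-bearing ether carbon) is made by a photoredox/chromium decarboxylative radical addition that sets both stereocentres; the acetate is put on in the same flask.
3. 6 and 9 ⇒ one common phenol 3 (4-bromo-2,6-dimethoxyphenol): Br is turned into CHO for ring A, and the OH is alkylated for ring B.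
4. 3 ⇒ 4-bromophenol 1 by double ortho-iodination and copper-catalysed methoxylation.
5. No ring is formed; both benzene rings come from 1.

Assumption: the SMILES is read as the (1R,2R)-threo benzylic acetate (7R,8R in neolignan numbering) with an (E)-allylic alcohol; both antipodes of the chiral ligand in step 6 are taken as available, and the one giving Si-face addition to the aldehyde is used.

**Route**

Step 1
Reactants: 1 4-bromophenol
Product: 2 4-bromo-2,6-diiodophenol
Conditions: NIS (2.1 equiv), TsOH·H2O (10 mol %), MeCN, 20 °C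
Reagents that add atoms: N-iodosuccinimide, O=C1CCC(=O)N1I
Why: Electrophilic aromatic iodination: OH directs ortho/para, para is blocked by Br, so both iodine atoms enter at C2 and C6.

Step 2
Reactants: 2 4-bromo-2,6-diiodophenol
Product: 3 4-bromo-2,6-dimethoxyphenol
Conditions: NaOMe (8 equiv), CuI (20 mol %), MeOH/DMF, 80 °C; aq HCl work-up
Reagents that add atoms: sodium methoxide, C[O-].[Na+]
Why: Ullmann-type copper-catalysed C–O coupling: C–I bonds react with copper methoxide much faster than C–Br and the neighbouring phenoxide holds copper at the ortho positions, so both iodides are exchanged for OMe at 80 °C while the para bromide stays.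

Step 3
Reactants: 3 4-bromo-2,6-dimethoxyphenol (part of the batch)
Product: 4 5-bromo-1,2,3-trimethoxybenzene
Conditions: MeI, K2CO3, acetone, reflux
Reagents that add atoms: iodomethane, CI
Why: Williamson ether synthesis: SN2 attack of the phenoxide on MeI; the aryl bromide is inert.

Step 4
Reactants: 4 5-bromo-1,2,3-trimethoxybenzene
Product: 6 3,4,5-trimethoxybenzaldehyde, via (3,4,5-trimethoxyphenyl)lithium 5 (not isolated)
Conditions: n-BuLi, THF, −78 °C; DMF, −78 → 0 °C; aq HCl
Reagents that add atoms: N,N-dimethylformamide, CN(C)C=O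
Why: Bromine–lithium exchange followed by Bouveault formylation: the aryllithium adds to DMF and the hemiaminal alkoxide releases the aldehyde only on acidic work-up, so there is no over-addition.

Step 5
Reactants: 3 4-bromo-2,6-dimethoxyphenol; 7 methyl 2-bromopropanoate (racemic)
Product: 9 2-(4-bromo-2,6-dimethoxyphenoxy)propanoic acid (racemic), via methyl ester 8 (not isolated)
Conditions: K2CO3, DMF, 60 °C; then LiOH, THF/H2O, 20 °C; aq HCl
Reagents that add atoms: lithium hydroxide, [Li+].[OH-]
Why: Williamson ether synthesis (SN2 of the phenoxide on the α-bromo ester) followed by saponification in the same flask; the stereocentre is left racemic because it becomes a planar radical in step 6.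

Step 6
Reactants: 6 3,4,5-trimethoxybenzaldehyde (1.0 equiv); 9 2-(4-bromo-2,6-dimethoxyphenoxy)propanoic acid (1.5 equiv)
Product: 11 (1R,2R)-2-(4-bromo-2,6-dimethoxyphenoxy)-1-(3,4,5-trimethoxyphenyl)propyl acetate, via alcohol 10 (not isolated)
Conditions: CrCl2 (10 mol %), chiral indane-fused cyano-bis(oxazoline) ligand (12 mol %), 4CzIPN (2 mol %), Cs2CO3 (10 mol %), DME, 450 nm LEDs, 20 °C; then Ac2O, Et3N, DMAP, 20 °C
Reagents that add atoms: acetic anhydride, CC(=O)OC(C)=O
Why: Proposed new method: excited 4CzIPN oxidises the carboxylate of 9, loss of CO2 gives the planar 1-(aryloxy)ethyl radical, ligand-bound divalent chromium captures it as a trivalent alkylchromium that adds to the Si face of aldehyde 6 (Nozaki–Hiyama–Kishi-type radical–polar crossover), acid 9 protonates the chromium alkoxide and the reduced photocatalyst returns chromium to the divalent state; because C8 passes through the radical and a reversibly homolysed C–Cr bond, both racemic-acid enantiomers converge and C7 and C8 are fixed together in the ligand-controlled addition (the ligand antipode and the threo/erythro ratio are unproven and must be found by screening), the closest known reactions being photoredox/chromium dual-catalytic alkylation of aldehydes and chromium-catalysed asymmetric cross aza-pinacol coupling, after which DMAP-catalysed acyl transfer acetylates the alcohol without touching either stereocentre.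

Step 7
Reactants: 11 (1R,2R)-2-(4-bromo-2,6-dimethoxyphenoxy)-1-(3,4,5-trimethoxyphenyl)propyl acetate; 12 prop-2-yn-1-ol
Product: 14 (1R,2R)-2-{4-[(1E)-3-hydroxyprop-1-en-1-yl]-2,6-dimethoxyphenoxy}-1-(3,4,5-trimethoxyphenyl)propyl acetate, via bis-boryl alkene 13 (not isolated)
Conditions: 12 (1.5 equiv), HBpin (2.2 equiv per alkyne), Cp2Zr(H)Cl (10 mol %), Et3N (10 mol %), 60 °C; then 11, Pd(OAc)2 (3 mol %), SPhos (6 mol %), K3PO4, THF/H2O, 45 °C
Reagents that add atoms: none
Why: Zirconium-catalysed syn hydroboration of the terminal alkyne (the OH is masked in the flask as its borate) fixes the E geometry, and Suzuki–Miyaura coupling transfers the alkenyl group with retention, while phosphate at 45 °C leaves the benzylic acetate and both stereocentres untouched.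

**Compound list**
1 | 4-bromophenol | Oc1ccc(Br)cc1 | starting material
2 | 4-bromo-2,6-diiodophenol | Oc1c(I)cc(Br)cc1I | intermediate
3 | 4-bromo-2,6-dimethoxyphenol | COc1cc(Br)cc(OC)c1O | intermediate
4 | 5-bromo-1,2,3-trimethoxybenzene | COc1cc(Br)cc(OC)c1OC | intermediate
5 | (3,4,5-trimethoxyphenyl)lithium (not isolated) | [Li]c1cc(OC)c(OC)c(OC)c1 | intermediate
6 | 3,4,5-trimethoxybenzaldehyde | COc1cc(C=O)cc(OC)c1OC | intermediate
7 | methyl 2-bromopropanoate (racemic) | COC(=O)C(C)Br | starting material
8 | methyl 2-(4-bromo-2,6-dimethoxyphenoxy)propanoate (racemic, not isolated) | COC(=O)C(C)Oc1c(OC)cc(Br)cc1OC | intermediate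
9 | 2-(4-bromo-2,6-dimethoxyphenoxy)propanoic acid (racemic) | CC(Oc1c(OC)cc(Br)cc1OC)C(=O)O | intermediate
10 | (1R,2R)-2-(4-bromo-2,6-dimethoxyphenoxy)-1-(3,4,5-trimethoxyphenyl)propan-1-ol (not isolated) | COc1cc([C@@H](O)[C@@H](C)Oc2c(OC)cc(Br)cc2OC)cc(OC)c1OC | intermediate
11 | (1R,2R)-2-(4-bromo-2,6-dimethoxyphenoxy)-1-(3,4,5-trimethoxyphenyl)propyl acetate | COc1cc([C@@H](OC(C)=O)[C@@H](C)Oc2c(OC)cc(Br)cc2OC)cc(OC)c1OC | intermediate
12 | prop-2-yn-1-ol | C#CCO | starting material
13 | 4,4,5,5-tetramethyl-2-[(1E)-3-[(4,4,5,5-tetramethyl-1,3,2-dioxaborolan-2-yl)oxy]prop-1-en-1-yl]-1,3,2-dioxaborolane (not isolated) | CC1(C)OB(/C=C/COB2OC(C)(C)C(C)(C)O2)OC1(C)C | intermediate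
14 | (1R,2R)-2-{4-[(1E)-3-hydroxyprop-1-en-1-yl]-2,6-dimethoxyphenoxy}-1-(3,4,5-trimethoxyphenyl)propyl acetate | COc1cc([C@@H](OC(C)=O)[C@@H](C)Oc2c(OC)cc(/C=C/CO)cc2OC)cc(OC)c1OC | target

**Totals**
Total step count: 7. Longest linear sequence: 6 (steps 1, 2, 3, 4, 6, 7).

**Three steps most likely to fail, each with one fallback**

Step 6 (no precedent for enantio- and diastereocontrol with an α-aryloxyalkyl chromium species; erythro product or low ee is possible). The fallback sets out from phenol 3 and aryllithium 5 and comes back to the route at 11. It takes C8 from the chiral pool instead of the radical step.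
- Mitsunobu reaction of 3 with ethyl (S)-lactate (CCOC(=O)[C@H](C)O; PPh3, DIAD, THF, 0 → 20 °C) goes with inversion to ethyl (2R)-2-(4-bromo-2,6-dimethoxyphenoxy)propanoate F2.
- MeNHOMe·HCl and i-PrMgCl (THF, −20 °C) convert it into (2R)-2-(4-bromo-2,6-dimethoxyphenoxy)-N-methoxy-N-methylpropanamide F3.
- Addition of aryllithium 5 (THF, −78 °C) gives (2R)-2-(4-bromo-2,6-dimethoxyphenoxy)-1-(3,4,5-trimethoxyphenyl)propan-1-one F4.
- Felkin–Anh reduction with LiBH(s-Bu)3 (THF, −78 °C) gives the threo alcohol 10, now isolated.
- Ac2O, Et3N and DMAP give 11.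

Step 2 (the para bromide may be partly methoxylated or the iodides reduced on the electron-rich phenoxide). The fallback sets out from 2 and comes back at 4 and then at 3.
- The phenol is methylated first (MeI, K2CO3, acetone) to 5-bromo-1,3-diiodo-2-methoxybenzene F1.
- The copper methoxylation is then run on this neutral arene (CuI, 1,10-phenanthroline, NaOMe, MeOH/toluene, 80 °C), where aryl iodides react and the aryl bromide does not; this gives 4.
- The phenol 3 needed for step 5 is made from part of 4 with AlCl3 (CH2Cl2, 0 → 20 °C), which cleaves only the central methoxy group that is twisted out of the ring plane between its two neighbours.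

Step 7 (one-flask hydroboration of the free propargylic alcohol may be incomplete, and aqueous base may cleave some acetate). The fallback sets out from 11 and comes back at 14.
- Heck–Mizoroki reaction of 11 with acrolein (C=CC=O; Pd(OAc)2, P(o-tol)3, KHCO3, Bu4NCl, DMF, 80 °C) gives (1R,2R)-2-{2,6-dimethoxy-4-[(1E)-3-oxoprop-1-en-1-yl]phenoxy}-1-(3,4,5-trimethoxyphenyl)propyl acetate F5.
- Luche reduction (NaBH4, CeCl3·7H2O, MeOH, −20 °C) reduces only the aldehyde, in 1,2-fashion, and gives 14 with the acetate intact.

**Further compounds**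
F1 | step 2 | 5-bromo-1,3-diiodo-2-methoxybenzene | COc1c(I)cc(Br)cc1I
F2 | step 6 | ethyl (2R)-2-(4-bromo-2,6-dimethoxyphenoxy)propanoate | C[C@@H](Oc1c(OC)cc(Br)cc1OC)C(=O)OCC
F3 | step 6 | (2R)-2-(4-bromo-2,6-dimethoxyphenoxy)-N-methoxy-N-methylpropanamide | C[C@@H](Oc1c(OC)cc(Br)cc1OC)C(=O)N(C)OC
F4 | step 6 | (2R)-2-(4-bromo-2,6-dimethoxyphenoxy)-1-(3,4,5-trimethoxyphenyl)propan-1-one | C[C@@H](Oc1c(OC)cc(Br)cc1OC)C(=O)c1cc(OC)c(OC)c(OC)c1
F5 | step 7 | (1R,2R)-2-{2,6-dimethoxy-4-[(1E)-3-oxoprop-1-en-1-yl]phenoxy}-1-(3,4,5-trimethoxyphenyl)propyl acetate | COc1cc([C@@H](OC(C)=O)[C@@H](C)Oc2c(OC)cc(/C=C/C=O)cc2OC)cc(OC)c1OC
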